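The C18 hydroxyl of the target is traced back to a C18–Si bond, so the whole route rests on disconnecting C18–O to a C18–H bond of a gem-dimethyl decalin made from larixol. The key step uses the equatorial 6α-oxygen on ring B, which lies syn across C5 to the equatorial 4α-methyl (C18) on ring A: a rhodium-catalysed dehydrogenative silylation of the 6-O-diethylsilyl ether forms the C18–Si bond, closes a six-membered oxasilinane (O6, Si, C18, C4, C5, C6) and makes C4 stereogenic in one operation. The precursor is an alkene-free trans-decalin with O6–SiHEt2, O8–SiMe3 and the C13 ketone as a dioxolane; oxidation and a butenolide annulation finish the synthesis.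

Key step: step 7

Remark on the chemistry: labdane numbering is used, with primed locants for the butenolide (O1′, C2′ carbonyl, C3′, C4′ bearing the methyl, C5′). The tertiary O8 cannot be silylated ahead of the more reactive secondary O6, so both are trimethylsilylated and O6 is then released. Commercial (+)-larixol supplies C5, C6, C9 and C10. The two small coupling partners 15 and 19 are each made in one step.

Step 1
Reactants: 1 larixol, (13S)-labda-8(17),14-diene-6α,13-diol
Product: 2 6α-hydroxy-14,15-dinorlabd-8(17)-en-13-one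
Conditions: KMnO4, acetone/H2O, 0 °C → rt
Reagents that add atoms: none
Why: Permanganate degradation of the tertiary vinyl carbinol (dihydroxylation of the monosubstituted C14=C15 alkene, then oxidative glycol cleavage) should excise C14 and C15 and leave the original O13 as the ketone oxygen, the hindered 1,1-disubstituted C8(17) alkene and the 6α-alcohol reacting more slowly; no ring stereocentre is involved.

Step 2
Reactants: 2 6α-hydroxy-14,15-dinorlabd-8(17)-en-13-one
Product: 3 13,13-ethylenedioxy-14,15-dinorlabd-8(17)-en-6α-ol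
Conditions: HOCH2CH2OH, PPTS, benzene, reflux (Dean–Stark)
Reagents that add atoms: ethylene glycol, OCCO
Why: Acid-catalysed ketalisation driven by azeotropic removal of water masks the ketone against hydride and hydrosilane in later steps, and the weak acid should leave the exocyclic alkene in place.

Step 3
Reactants: 3 13,13-ethylenedioxy-14,15-dinorlabd-8(17)-en-6α-ol
Product: 4 8α,17-epoxy-13,13-ethylenedioxy-14,15-dinorlabdan-6α-ol
Conditions: mCPBA, NaHCO3, CH2Cl2, 0 °C
Reagents that add atoms: mCPBA (3-chloroperoxybenzoic acid), OOC(=O)c1cccc(Cl)c1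
Why: Prilezhaev epoxidation from the α-face (equatorial approach at C8) sets C8 with oxygen α and C17 β, because the β-face of C8=C17 is screened by the syn-axial C20 methyl on C10 and by the C9 side chain while the 6α-hydroxyl can guide the peracid by hydrogen bonding.

Step 4
Reactants: 4 8α,17-epoxy-13,13-ethylenedioxy-14,15-dinorlabdan-6α-ol
Product: 5 13,13-ethylenedioxy-14,15-dinorlabdane-6α,8α-diol
Conditions: LiAlH4, THF, reflux
Reagents that add atoms: none
Why: Hydride reduction of the epoxide by SN2 attack at the unhindered primary C17 turns C17 into the axial β-methyl and leaves the C8–O bond, and thus the 8α configuration, untouched; the dioxolane is inert to LiAlH4.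

Step 5
Reactants: 5 13,13-ethylenedioxy-14,15-dinorlabdane-6α,8α-diol
Product: 7 13,13-ethylenedioxy-8α-(trimethylsilyloxy)-14,15-dinorlabdan-6α-ol, via bis(trimethylsilyl) ether 6 (not isolated)
Conditions: N-(trimethylsilyl)imidazole (neat), 60 °C; then K2CO3 (cat.), MeOH, 0 °C
Reagents that add atoms: N-(trimethylsilyl)imidazole, C[Si](C)(C)n1ccnc1
Why: Exhaustive O-silylation with a powerful, non-acidic silyl donor is followed by base-catalysed methanolysis, which should cleave the secondary 6-O-silyl ether far faster than the tertiary 8-O-silyl ether and so free O6 alone; the dioxolane tolerates both stages.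

Step 6
Reactants: 7 13,13-ethylenedioxy-8α-(trimethylsilyloxy)-14,15-dinorlabdan-6α-ol; 8 diethylsilane
Product: 9 6α-(diethylsilyloxy)-13,13-ethylenedioxy-8α-(trimethylsilyloxy)-14,15-dinorlabdane
Conditions: Et2SiH2, [Ir(cod)OMe]2 (cat.), THF, rt; volatiles removed in vacuo
Reagents that add atoms: diethylsilane (8), CC[SiH2]CC
Why: Iridium-catalysed dehydrogenative O-silylation of a secondary alcohol with a dihydrosilane stops after one Si–H bond has reacted at room temperature, and the moisture-sensitive (hydrido)silyl ether is taken on crude.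

Step 7
Reactants: 9 6α-(diethylsilyloxy)-13,13-ethylenedioxy-8α-(trimethylsilyloxy)-14,15-dinorlabdane
Product: 10 oxasilinane in which SiEt2 joins O6 and C18 (the 4α-CH2) of 13,13-ethylenedioxy-8α-(trimethylsilyloxy)-14,15-dinorlabdane; C19 remains the 4β-methyl
Conditions: [Rh(cod)Cl]2 (cat.), Xantphos (cat.), norbornene, THF, 100–120 °C (sealed tube)
Reagents that add atoms: none
Why: The Si–H bond of 9 adds oxidatively to the monovalent rhodium chloride–Xantphos complex, norbornene takes up the hydrogen (leaving as norbornane) to give a rhodium silyl species, and the tethered metal then cleaves a C18–H bond to a seven-membered silyl(alkyl) rhodacycle from which C–Si reductive elimination releases 10; this is the established rhodium-catalysed dehydrogenative δ-C(sp3)–H silylation of (hydrido)silyl ethers. The one new ring, the oxasilinane O6–Si–C18–C4–C5–C6, is closed by cyclometalation followed by C–Si reductive elimination and should sit as a chair peri-fused to rings A and B around C5. The new stereocentre C4 arises by desymmetrisation of the gem-dimethyl group under substrate control: in the rigid trans-decalin the chain O6–C6–C5–C4–C18 has two gauche torsions of opposite sign (a syn-pentane array that closes to a chair), whereas the axial C19 has two of the same sign and would need a twist-boat. Site selectivity is what the step needs, and the skeleton supplies it: the three γ-carbons C4, C8 and C10 carry no hydrogen, so no five-membered closure can compete, and the other δ-carbons (C1, C3, C9, C17, C20) are held anti-periplanar in their chains to O6. Chemoselectivity is secured by the absence of any alkene or free hydroxyl, O8 being capped as its trimethylsilyl ether and C13 as a dioxolane.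

Step 8
Reactants: 10 O6–SiEt2–C18 oxasilinane
Product: 12 6α,8α,18-trihydroxy-14,15-dinorlabdan-13-one, via 8-O-silylated 6α,18-diol 11 (not isolated)
Conditions: 30% H2O2, KF, KHCO3, THF/MeOH, 50 °C; aqueous Na2S2O3 work-up; then 1 M HCl, THF, rt
Reagents that add atoms: hydrogen peroxide, OO; water, O
Why: Tamao oxidation (fluoride/bicarbonate-activated silicon, migration of C18 from silicon to peroxide oxygen) converts the C18–Si bond into C18–OH and releases O6 without touching C4, and aqueous acid then hydrolyses the dioxolane and the tertiary silyl ether in the same operation.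

Step 9
Reactants: 13 3-bromo-1-(trimethylsilyl)prop-1-yne; 14 triethyl phosphite
Product: 15 diethyl [3-(trimethylsilyl)prop-2-yn-1-yl]phosphonate
Conditions: P(OEt)3 (neat), 110 °C, EtBr distilled off
Reagents that add atoms: triethyl phosphite (14), CCOP(OCC)OCC
Why: Michaelis–Arbuzov reaction of the primary propargylic bromide with the phosphite, the silyl cap on the alkyne suppressing allenyl phosphonate formation.

Step 10
Reactants: 12 6α,8α,18-trihydroxy-14,15-dinorlabdan-13-one; 15 diethyl [3-(trimethylsilyl)prop-2-yn-1-yl]phosphonate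
Product: 17 (13E)-enyne triol (chain C12–C13(CH3)=C14H–C15≡C5′H on the 6α,8α,18-triol), via C-silylated enyne 16 (not isolated)
Conditions: 15 (excess), LiN(SiMe3)2, THF, −78 °C → rt; then K2CO3, MeOH, rt
Reagents that add atoms: diethyl [3-(trimethylsilyl)prop-2-yn-1-yl]phosphonate (15), CCOP(=O)(CC#C[Si](C)(C)C)OCC
Why: Horner–Wadsworth–Emmons olefination of the methyl ketone should place the alkynyl group trans to the larger C12 chain (13E, any minor Z isomer being removed by chromatography), and methoxide-mediated protodesilylation of the alkynylsilane follows; the free hydroxyls are accommodated by excess reagent.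

Step 11
Reactants: 18 but-2-ynoic acid
Product: 19 (Z)-3-iodobut-2-enoic acid
Conditions: NaI, AcOH, 115 °C
Reagents that add atoms: sodium iodide, [Na+].[I-]
Why: Hydroiodination of the ynoic acid by conjugate addition of iodide and anti protonation should deliver the Z-β-iodo acid.

Step 12
Reactants: 17 (13E)-enyne triol; 19 (Z)-3-iodobut-2-enoic acid
Product: 21 target, the (5′Z,13E)-4′-methyl-γ-ylidenebutenolide of the 6α,8α,18-triol, via dienynoic acid 20 (not isolated)
Conditions: PdCl2(PPh3)2 (cat.), CuI (cat.), Et3N, MeCN, rt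
Reagents that add atoms: (Z)-3-iodobut-2-enoic acid (19), C/C(I)=C/C(=O)O
Why: Sonogashira coupling (oxidative addition of the C–I bond to zerovalent palladium formed in situ, with retention of the Z geometry, and transmetalation from the copper acetylide) gives the (Z)-en-ynoic acid, whose carboxylate then adds anti across the metal-activated alkyne in a 5-exo-dig lactonisation to set the (Z)-C15=C5′ bond; the free hydroxyls and the 13E alkene are spectators.

Compound list
1 | larixol, (13S)-labda-8(17),14-diene-6α,13-diol | C=C[C@@](C)(O)CC[C@@H]1[C@@]2(C)CCCC(C)(C)[C@@H]2[C@@H](O)CC1=C | starting material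
2 | 6α-hydroxy-14,15-dinorlabd-8(17)-en-13-one | CC(=O)CC[C@@H]1[C@@]2(C)CCCC(C)(C)[C@@H]2[C@@H](O)CC1=C | intermediate
3 | 13,13-ethylenedioxy-14,15-dinorlabd-8(17)-en-6α-ol | CC1(CC[C@@H]2[C@@]3(C)CCCC(C)(C)[C@@H]3[C@@H](O)CC2=C)OCCO1 | intermediate
4 | 8α,17-epoxy-13,13-ethylenedioxy-14,15-dinorlabdan-6α-ol | CC1(CC[C@@H]2[C@@]3(C)CCCC(C)(C)[C@@H]3[C@@H](O)C[C@@]2(C4)O4)OCCO1 | intermediate
5 | 13,13-ethylenedioxy-14,15-dinorlabdane-6α,8α-diol | CC1(CC[C@@H]2[C@@]3(C)CCCC(C)(C)[C@@H]3[C@@H](O)C[C@@]2(C)O)OCCO1 | intermediate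
6 | 13,13-ethylenedioxy-6α,8α-bis(trimethylsilyloxy)-14,15-dinorlabdane | CC1(CC[C@@H]2[C@@]3(C)CCCC(C)(C)[C@@H]3[C@@H](O[Si](C)(C)C)C[C@@]2(C)O[Si](C)(C)C)OCCO1 | intermediate
7 | 13,13-ethylenedioxy-8α-(trimethylsilyloxy)-14,15-dinorlabdan-6α-ol | CC1(CC[C@@H]2[C@@]3(C)CCCC(C)(C)[C@@H]3[C@@H](O)C[C@@]2(C)O[Si](C)(C)C)OCCO1 | intermediate
8 | diethylsilane | CC[SiH2]CC | starting material
9 | 6α-(diethylsilyloxy)-13,13-ethylenedioxy-8α-(trimethylsilyloxy)-14,15-dinorlabdane | CC1(CC[C@@H]2[C@@]3(C)CCCC(C)(C)[C@@H]3[C@@H](O[SiH](CC)CC)C[C@@]2(C)O[Si](C)(C)C)OCCO1 | intermediate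
10 | oxasilinane with SiEt2 joining O6 and C18 (4α-CH2); 8α-OSiMe3; C13 dioxolane | CC1(CC[C@@H]2[C@@]3(C)CCC[C@@](C)(C[Si]4(CC)CC)[C@@H]3[C@@H](O4)C[C@@]2(C)O[Si](C)(C)C)OCCO1 | intermediate
11 | 13,13-ethylenedioxy-8α-(trimethylsilyloxy)-14,15-dinorlabdane-6α,18-diol | CC1(CC[C@@H]2[C@@]3(C)CCC[C@@](C)(CO)[C@@H]3[C@@H](O)C[C@@]2(C)O[Si](C)(C)C)OCCO1 | intermediate
12 | 6α,8α,18-trihydroxy-14,15-dinorlabdan-13-one | CC(=O)CC[C@@H]1[C@@]2(C)CCC[C@@](C)(CO)[C@@H]2[C@@H](O)C[C@@]1(C)O | intermediate
13 | 3-bromo-1-(trimethylsilyl)prop-1-yne | C[Si](C)(C)C#CCBr | starting material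
14 | triethyl phosphite | CCOP(OCC)OCC | starting material
15 | diethyl [3-(trimethylsilyl)prop-2-yn-1-yl]phosphonate | CCOP(=O)(CC#C[Si](C)(C)C)OCC | intermediate
16 | C-silylated (13E)-enyne triol, chain C13(CH3)=C14H–C15≡C5′–SiMe3 | C[Si](C)(C)C#C/C=C(\C)CC[C@@H]1[C@@]2(C)CCC[C@@](C)(CO)[C@@H]2[C@@H](O)C[C@@]1(C)O | intermediate
17 | (13E)-enyne triol, chain C13(CH3)=C14H–C15≡C5′H | C#C/C=C(\C)CC[C@@H]1[C@@]2(C)CCC[C@@](C)(CO)[C@@H]2[C@@H](O)C[C@@]1(C)O | intermediate
18 | but-2-ynoic acid | CC#CC(=O)O | starting material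
19 | (Z)-3-iodobut-2-enoic acid | C/C(I)=C/C(=O)O | intermediate
20 | (2′Z,13E)-dienynoic acid, HO2C–C3′H=C4′(CH3)–C5′≡C15–C14H=C13(CH3)– on the triol | OC(=O)/C=C(/C)C#C/C=C(\C)CC[C@@H]1[C@@]2(C)CCC[C@@](C)(CO)[C@@H]2[C@@H](O)C[C@@]1(C)O | intermediate
21 | CNP0126806.1, (5′Z,13E)-γ-ylidenebutenolide of the 6α,8α,18-triol | CC1=CC(=O)O/C1=C\C=C(/C)CC[C@@H]1[C@@]2(C)CCC[C@@](C)(CO)[C@@H]2[C@@H](O)C[C@@]1(C)O | target

Total step count: 12. Longest linear sequence: 10 steps (steps 1–8, 10 and 12, from larixol).

Steps most likely to fail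

1. Step 7. The tethered rhodium silyl may cleave the hindered, neopentyl-type C18–H bond too slowly, so that redistribution at silicon or loss of the silyl ether takes over, or site selectivity may erode toward C19. The fallback replaces metal-catalysed C–H silylation by a radical hydrogen transfer that uses the same O6/C18 proximity. It sets out from alcohol 7. A hypoiodite reaction (PhI(OAc)2, I2, cyclohexane, visible light) should generate the 6-alkoxy radical, which abstracts a C18 hydrogen through a six-membered transition state; iodination and ring closure should give the 6α,18-cyclic ether F1. Oxidation of the ether methylene with RuCl3 (cat.) and NaIO4 in a buffered CCl4/MeCN/H2O mixture should give the 18,6α-lactone F2. Reduction with LiAlH4 opens the lactone to the 6α,18-diol, and the route is rejoined at 11, just before the acid stage of step 8.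

2. Step 10. Olefination of a methyl ketone may show poor E/Z selectivity, and the O8 alkoxide may close onto C13 as a hemiketal and slow the addition. The fallback builds the trisubstituted alkene by syn carbometalation of an alkyne, which fixes the geometry. It sets out from ketone 12. Silylation with Et3SiOTf and 2,6-lutidine in CH2Cl2 at −78 °C should give the 6,8,18-tris(triethylsilyl) ether F3. Kinetic enolisation with LiN(iPr)2 and trapping with ClP(O)(OEt)2 gives the terminal enol diethyl phosphate F4, which more LiN(iPr)2 eliminates in the same flask to the terminal alkyne F5. Zirconium-catalysed carboalumination (AlMe3, Cp2ZrCl2, CH2Cl2) followed by I2 should give the (E)-vinyl iodide F6 with the methyl and iodine cis. Sonogashira coupling with ethynyltrimethylsilane (PdCl2(PPh3)2, CuI, Et3N) gives the fully silylated enyne F7. Bu4NF in THF removes all four silyl groups, and the route is rejoined at 17.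

3. Step 5. The rate difference between methanolysis of the two silyl ethers may be too small, leading to over-cleavage back to the diol or incomplete release of O6. The fallback differentiates the two oxygens by acylation reactivity, not by silyl ether lability. It sets out from diol 5. Ac2O, pyridine and DMAP should acylate only the secondary alcohol, giving the 6-O-acetate F8. N-(trimethylsilyl)imidazole then silylates the tertiary alcohol to give the 6-O-acetyl-8-O-trimethylsilyl compound F9. LiAlH4 in Et2O at 0 °C removes the acetate reductively without touching the silyl ether, and the route is rejoined at 7.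

Further compounds
F1 | step 7 | 6α,18-epoxy-13,13-ethylenedioxy-8α-(trimethylsilyloxy)-14,15-dinorlabdane (cyclic ether O6–C18) | CC1(CC[C@@H]2[C@@]3(C)CCC[C@@](C)(C4)[C@@H]3[C@@H](O4)C[C@@]2(C)O[Si](C)(C)C)OCCO1
F2 | step 7 | 13,13-ethylenedioxy-8α-(trimethylsilyloxy)-14,15-dinorlabdan-18,6α-olide | CC1(CC[C@@H]2[C@@]3(C)CCC[C@@](C)(C4=O)[C@@H]3[C@@H](O4)C[C@@]2(C)O[Si](C)(C)C)OCCO1
F3 | step 10 | 6α,8α,18-tris(triethylsilyloxy)-14,15-dinorlabdan-13-one | CC(=O)CC[C@@H]1[C@@]2(C)CCC[C@@](C)(CO[Si](CC)(CC)CC)[C@@H]2[C@@H](O[Si](CC)(CC)CC)C[C@@]1(C)O[Si](CC)(CC)CC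
F4 | step 10 | terminal enol diethyl phosphate of F3 | C=C(OP(=O)(OCC)OCC)CC[C@@H]1[C@@]2(C)CCC[C@@](C)(CO[Si](CC)(CC)CC)[C@@H]2[C@@H](O[Si](CC)(CC)CC)C[C@@]1(C)O[Si](CC)(CC)CC
F5 | step 10 | terminal alkyne C12–C13≡C14H, tris(triethylsilyl) ether | C#CCC[C@@H]1[C@@]2(C)CCC[C@@](C)(CO[Si](CC)(CC)CC)[C@@H]2[C@@H](O[Si](CC)(CC)CC)C[C@@]1(C)O[Si](CC)(CC)CC
F6 | step 10 | (13E)-14-iodo alkene C13(CH3)=C14H–I, tris(triethylsilyl) ether | I/C=C(\C)CC[C@@H]1[C@@]2(C)CCC[C@@](C)(CO[Si](CC)(CC)CC)[C@@H]2[C@@H](O[Si](CC)(CC)CC)C[C@@]1(C)O[Si](CC)(CC)CC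
F7 | step 10 | C-trimethylsilyl (13E)-enyne, tris(triethylsilyl) ether | C[Si](C)(C)C#C/C=C(\C)CC[C@@H]1[C@@]2(C)CCC[C@@](C)(CO[Si](CC)(CC)CC)[C@@H]2[C@@H](O[Si](CC)(CC)CC)C[C@@]1(C)O[Si](CC)(CC)CC
F8 | step 5 | 6α-acetoxy-13,13-ethylenedioxy-14,15-dinorlabdan-8α-ol | CC1(CC[C@@H]2[C@@]3(C)CCCC(C)(C)[C@@H]3[C@@H](OC(C)=O)C[C@@]2(C)O)OCCO1
F9 | step 5 | 6α-acetoxy-13,13-ethylenedioxy-8α-(trimethylsilyloxy)-14,15-dinorlabdane | CC1(CC[C@@H]2[C@@]3(C)CCCC(C)(C)[C@@H]3[C@@H](OC(C)=O)C[C@@]2(C)O[Si](C)(C)C)OCCO1
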